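## Structural features

The target is a 4-methylcyclohex-3-ene, numbered here C1 to C6. C1 carries a 2,4-dihydroxy-3-prenylbenzoyl group (ring A). C2 carries a 2,6-dihydroxyphenyl group (ring B) that bears an (E)-4-hydroxycinnamoyl unit (ring D) at its 3-position. C6 carries a 2,4-dihydroxyphenyl group (ring C); C3=C4 is the ring alkene with the methyl group on C4, and C5 is a methylene. The stereocentres C6, C1 and C2 are contiguous and the aroyl group is trans to both aryl groups (1S,2S,6R in this numbering), so rings B and C are cis to each other and all three groups can be equatorial. Fragile elements are the prenyl group between two phenols (acid closes it to a chroman), the ring alkene flanked by ortho-hydroxyaryl groups (acid-promoted ether formation), the 2′-hydroxychalcone on ring B (flavanone closure), the enolisable C1 and seven free phenols. The real difficulty is the trans,trans triad in one absolute configuration on a ring whose alkene must sit at C3=C4, together with the crowding at C2 (ring B has two ortho oxygens) and the need to tell three resorcinol-type rings apart. The key step exploits the fact that the ring A carbonyl, C1, C2 and ring B form a 2′-hydroxychalcone once C1=C2 is an alkene, and that the ortho-hydroxyl and carbonyl of ring A can chelate boron. C3 to C6 with ring C then make a 1-aryl-3-methyl diene, and a silyl group on C3 allows the alkene formed at C4=C5 to be moved to C3=C4.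

## Logic of the disconnections

**21 from 19.** The last retrosynthetic move re-caps the phenols and puts silicon back on C3 with the alkene at C4=C5. The bonds "cut" are C5–H (replaced by C3–Si with allylic shift), five O–CH2OMe bonds and one O–acetyl bond. All acid-labile operations are thereby gathered into one final step, so the sensitive free polyphenol exists only once. The forward step must protonate C5 faster than the prenyl alkene and must not close chroman, ether or flavanone rings.

**19 from 17, 18 and carbon monoxide.** The aryl–C(=O) and C(=O)–CH= bonds of the ring B enone are cut. This removes ring D and a second Michael acceptor, so that 17 holds only one enone precursor and a robust bromide. The forward step must carbonylate an electron-rich ortho-alkoxy aryl bromide in the presence of a free phenol and an allylsilane.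

**17 from 16 and 7.** C1–C6 and C2–C3 are cut in one [4+2] retro-step. This is the largest simplification: one ring, two skeletal bonds and four stereocentres fall away, leaving two achiral, planar fragments of similar size. The forward step needs regiocontrol (silyl terminus to the β-carbon), the exo mode and one enone face.

**16 from 12 and 15.** The enone Cα=Cβ bond is cut (aldol condensation). Both halves are simple benzenoid compounds. The ketone must keep its 2-hydroxyl free for boron, and the aldehyde must be non-enolisable.

**12 from 11, 10, 9 and 8.** The 4-O–CH2OMe bond is cut, then the aryl C3–prenyl bond, which is traced back through a [3,3] shift to the 4-O–C(CH3)2 bond of 10 and to the alkyne 9. Forming the prenyl C–C bond sigmatropically avoids the poor regiochemistry of direct C-prenylation. It requires migration to C3 and not C5.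

**15 from 14 and 13.** The C–Br bond and the two O–CH2OMe bonds are cut. Bromination after protection keeps the ring from over-reacting; symmetry makes the two activated positions identical.

**7 from 4 and 6, then 4 from 3, 2 and 1, and 6 from 5.** The styrenyl C=C bond is cut (phosphonate olefination), then C–P, C–Br and the C2–CH3 bond of the vinylsilane. A Peterson olefination of the corresponding methyl enone with a bis(silyl)methyl anion was set aside, because the ketone enolises and nothing controls the geometry of the trisubstituted vinylsilane. Carbometalation of the silyl alkyne 1 fixes that geometry at the outset. The olefination must then react at the carbon next to phosphorus and give the E alkene.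

## Other disconnections considered

**Alternative 1:** The cut is at C2–C3 and C4–C5. In the forward step Ni(cod)2 (zerovalent nickel) with a chiral phosphine would couple the carbonyl of the prochiral cyclobutanone A1 with propyne A2. Oxidative cyclisation, β-carbon elimination of one enantiotopic ring bond and reductive elimination would give the (R)-enone A3.
- In its favour: the C6 centre comes from a catalyst and an achiral precursor, and the methyl-bearing alkene is born at C3=C4 with no silyl handle and no transposition. On alkene placement this is better than the chosen plan; on atom economy the two are equal.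
- Against it here: A3 holds one stereocentre and none of rings A or B. The carbonyl carbon (C2) must still become a C–aryl centre with the most hindered ring without moving the alkene, and C1 must be acylated regioselectively. Both new centres would rest on substrate control, and a terminal alkyne raises regiochemical and oligomerisation problems.
- Comparison: mechanistically elegant, but it solves the easiest third of the problem and would need clearly more steps after the key step than the chosen plan.

**Alternative 2:** The cut is at C3=C4. The second-generation Grubbs catalyst (H2IMes)(PCy3)Cl2Ru=CHPh would close the acyclic triene A4 to the all-trans ester A5, the two terminal CH2 groups leaving as a volatile olefin.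
- In its favour: the ring closure is the most dependable of all four plans, the alkene position is beyond doubt and no selectivity is at stake in the key step. On these points it is better than the chosen plan. It keeps the same bromide for the ring D endgame, which is equal.
- Against it here: the whole stereotriad must be built on an open chain beforehand by several stoichiometric stereocontrolled steps. Ring A cannot be present during metathesis because of its prenyl alkene. The ester at the crowded C1 must later be turned into an aryl ketone by an aryl-metal reagent that is incompatible with the aryl bromide.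
- Comparison: risk is moved from one step to many, and step economy is clearly worse.

**Alternative 3:** The cut is at C1–C6. Tetrabutylammonium fluoride and DBU would unmask the ring C phenoxide of the (Z)-keto acetate A6 and expel acetate to a para-quinone methide. The ring A ketone enolate would then add to C6 in a 6-exo-trig closure to give A7.
- In its favour: only C2 must be set in advance. C1 and C6 form under reversible, thermodynamic conditions that favour the all-equatorial isomer, which is better than the kinetic exo/endo control of the chosen plan. The ring A ketone is already in place and the bromide endgame is equal.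
- Against it here: A6 needs a Z-trisubstituted alkene next to a stereocentre and a differentiated silyl ether on ring C. The quinone methide can lose a proton from C5 to a conjugated diene or add fluoride or acetate. The precursor is linear and long.
- Comparison: stronger on stereochemical safety at C1 and C6, weaker on convergence and step count.

Key step: step 12

Assumption: the facial sense delivered by the vaulted biaryl borate cannot be predicted with certainty for this silyl diene; the ligand enantiomer is taken to be the one that gives the (1S,2S,3R,6R) adduct.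

## Route

Step 1
Reactants: 1 3-(trimethylsilyl)prop-2-yn-1-ol
Product: 2 (2E)-2-methyl-3-(trimethylsilyl)prop-2-en-1-ol
Conditions: MeMgCl (3 equiv), CuI (10 mol%), THF, 0 → 25 °C; aq NH4Cl
Reagents that add atoms: methylmagnesium chloride, C[Mg]Cl
Why: Copper-catalysed anti-carbomagnesiation of a propargylic alcohol; methyl adds to C2 and magnesium stays on C3 in a five-membered chelate cis to the CH2O arm, so protonation leaves silicon trans to CH2OH and cis to methyl, the E geometry the diene needs.

Step 2
Reactants: 2 (2E)-2-methyl-3-(trimethylsilyl)prop-2-en-1-ol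
Product: 3 [(1E)-3-bromo-2-methylprop-1-en-1-yl]trimethylsilane
Conditions: CBr4, PPh3, CH2Cl2, 0 °C
Reagents that add atoms: carbon tetrabromide, BrC(Br)(Br)Br
Why: Appel bromination; direct SN2 displacement at the primary allylic oxyphosphonium under neutral conditions, which the acid-sensitive vinylsilane tolerates without change of geometry.

Step 3
Reactants: 3 [(1E)-3-bromo-2-methylprop-1-en-1-yl]trimethylsilane
Product: 4 diethyl [(2E)-2-methyl-3-(trimethylsilyl)prop-2-en-1-yl]phosphonate
Conditions: P(OEt)3 (neat), 120 °C
Reagents that add atoms: triethyl phosphite, CCOP(OCC)OCC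
Why: Michaelis–Arbuzov reaction at the unhindered primary allylic carbon; no allylic shift is expected and bromoethane distils off.

Step 4
Reactants: 5 2,4-dihydroxybenzaldehyde
Product: 6 2,4-bis(methoxymethoxy)benzaldehyde
Conditions: MOMCl (3 equiv), i-Pr2NEt, CH2Cl2, 0 °C → reflux
Reagents that add atoms: chloromethyl methyl ether, COCCl
Why: O-alkylation of both phenols to base-stable acetals; the hydrogen-bonded 2-hydroxyl needs the excess and the warming.

Step 5
Reactants: 4 diethyl [(2E)-2-methyl-3-(trimethylsilyl)prop-2-en-1-yl]phosphonate; 6 2,4-bis(methoxymethoxy)benzaldehyde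
Product: 7 (1E,3E)-1-trimethylsilyl-2-methyl-4-[2,4-bis(methoxymethoxy)phenyl]buta-1,3-diene
Conditions: n-BuLi, THF, −78 °C; then 6, −78 → 25 °C
Reagents that add atoms: none
Why: Horner–Wadsworth–Emmons olefination of an allylic phosphonate with an aromatic aldehyde; reaction at the carbon next to phosphorus and syn-elimination should give the E styrenyl alkene, while the vinylsilane, set in step 1, is not part of the bond-forming event.

Step 6
Reactants: 8 2,4-dihydroxyacetophenone
Product: 9 1-[2-hydroxy-4-(2-methylbut-3-yn-2-yloxy)phenyl]ethanone
Conditions: 3-chloro-3-methylbut-1-yne, K2CO3, KI, CuI (5 mol%), acetone, reflux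
Reagents that add atoms: 3-chloro-3-methylbut-1-yne, CC(C)(Cl)C#C
Why: Copper-assisted O-alkylation with a tertiary propargylic chloride; only the 4-hydroxyl reacts because the 2-hydroxyl is held in the hydrogen bond to the acetyl group.

Step 7
Reactants: 9 1-[2-hydroxy-4-(2-methylbut-3-yn-2-yloxy)phenyl]ethanone
Product: 11 1-[2,4-dihydroxy-3-(3-methylbut-2-en-1-yl)phenyl]ethanone, via 1,1-dimethylallyl aryl ether 10 (not isolated)
Conditions: H2 (1 atm), Pd/CaCO3 poisoned with Pb(OAc)2 (Lindlar type), quinoline, xylene, 25 °C; filter; 130 °C
Reagents that add atoms: none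
Why: Semi-hydrogenation followed by aromatic Claisen rearrangement; the [3,3] shift inverts the allyl unit to the linear prenyl group and should go to C3, because the chelate of 2-OH and acetyl localises double-bond character in C3–C4.

Step 8
Reactants: 11 1-[2,4-dihydroxy-3-(3-methylbut-2-en-1-yl)phenyl]ethanone
Product: 12 1-[2-hydroxy-4-(methoxymethoxy)-3-(3-methylbut-2-en-1-yl)phenyl]ethanone
Conditions: MOMCl (1.1 equiv), K2CO3, acetone, 0 → 25 °C
Reagents that add atoms: chloromethyl methyl ether, COCCl
Why: Selective O-alkylation of the free 4-hydroxyl; the chelated 2-hydroxyl does not react with a weak base and stays free for boron in step 12.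

Step 9
Reactants: 13 2,6-dihydroxybenzaldehyde
Product: 14 2,6-bis(methoxymethoxy)benzaldehyde
Conditions: MOMCl (3 equiv), i-Pr2NEt, CH2Cl2, 0 °C → reflux
Reagents that add atoms: chloromethyl methyl ether, COCCl
Why: O-alkylation of both hydrogen-bonded phenols; the acetals survive the later hydroxide, borate and palladium steps.

Step 10
Reactants: 14 2,6-bis(methoxymethoxy)benzaldehyde
Product: 15 3-bromo-2,6-bis(methoxymethoxy)benzaldehyde
Conditions: NBS (1.0 equiv), MeCN, 0 → 25 °C
Reagents that add atoms: N-bromosuccinimide, O=C1CCC(=O)N1Br
Why: Electrophilic aromatic bromination ortho to one acetal oxygen, para to the other and meta to the formyl group; the two such positions are equivalent by symmetry and one equivalent limits dibromination.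

Step 11
Reactants: 12 1-[2-hydroxy-4-(methoxymethoxy)-3-(3-methylbut-2-en-1-yl)phenyl]ethanone; 15 3-bromo-2,6-bis(methoxymethoxy)benzaldehyde
Product: 16 (2E)-3-[3-bromo-2,6-bis(methoxymethoxy)phenyl]-1-[2-hydroxy-4-(methoxymethoxy)-3-(3-methylbut-2-en-1-yl)phenyl]prop-2-en-1-one
Conditions: KOH (aq), EtOH, 0 → 25 °C
Reagents that add atoms: none
Why: Claisen–Schmidt condensation of a methyl ketone with a non-enolisable aldehyde; E1cB dehydration gives the E enone, and acetals, aryl bromide and the phenoxide of the 2′-hydroxyl tolerate hydroxide.

Step 12
Reactants: 16 (2E)-3-[3-bromo-2,6-bis(methoxymethoxy)phenyl]-1-[2-hydroxy-4-(methoxymethoxy)-3-(3-methylbut-2-en-1-yl)phenyl]prop-2-en-1-one; 7 (1E,3E)-1-trimethylsilyl-2-methyl-4-[2,4-bis(methoxymethoxy)phenyl]buta-1,3-diene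
Product: 17 [(1S,2S,3R,6R)-2-[3-bromo-2,6-bis(methoxymethoxy)phenyl]-6-[2,4-bis(methoxymethoxy)phenyl]-4-methyl-3-(trimethylsilyl)cyclohex-4-en-1-yl][2-hydroxy-4-(methoxymethoxy)-3-(3-methylbut-2-en-1-yl)phenyl]methanone
Conditions: B(OPh)3 (1.5 equiv), VANOL (1.5 equiv, enantiomer chosen for 17), 4 Å MS, PhCF3, 25 °C; then 16 and 7 (2.5 equiv), 25 → 40 °C
Reagents that add atoms: none
Why: Diels–Alder reaction in which exchange at boron gives a six-membered chelate through the phenolic and carbonyl oxygens of 16, lowering the LUMO of the enone; the closest known reaction type is the chiral biaryl-borate-mediated [4+2] cycloaddition of 2′-hydroxychalcones with 1-aryl-3-methylbuta-1,3-dienes, here with silicon on the reacting diene terminus. The six-membered ring closes in one intermolecular, suprafacial–suprafacial [4+2] event that is concerted but asynchronous, C2–C3 leading and C1–C6 following. The silyl-bearing terminus has the largest HOMO coefficient, since bonding there leaves positive character on C4 where methyl, the aryl-allyl system and the β C–Si bond stabilise it, and it pairs with the β-carbon of the chelated enone. C1/C2 trans follows from the E geometry of 16, and C3/C6 cis from the two E alkenes of 7, which also places the C–Si bond pseudoaxial for the later transposition. C1/C6 trans needs the exo mode, with the bulky boron chelate turned away from the diene and ring B beneath it; the deep pocket of the vaulted ligand is chosen to favour this mode and to shield one enone face, which sets the absolute configuration of all four centres. Chemoselectivity rests on the free 2′-hydroxyl: only the chelated enone is activated, and the prenyl alkene and aryl bromide are spectators. The selectivity most at risk is exo versus endo, whereas early loss of silicon from part of the adduct would be harmless because it gives the alkene that step 14 makes anyway.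

Step 13
Reactants: 17 the cycloadduct named in step 12; 18 4-acetoxystyrene (4-ethenylphenyl acetate)
Product: 19 [(1S,2S,3R,6R)-2-{3-[(2E)-3-(4-acetoxyphenyl)prop-2-enoyl]-2,6-bis(methoxymethoxy)phenyl}-6-[2,4-bis(methoxymethoxy)phenyl]-4-methyl-3-(trimethylsilyl)cyclohex-4-en-1-yl][2-hydroxy-4-(methoxymethoxy)-3-(3-methylbut-2-en-1-yl)phenyl]methanone
Conditions: [Pd(cinnamyl)Cl]2 (2.5 mol%), n-BuP(1-Ad)2 (7.5 mol%), CO (5 bar), Et3N, 1,4-dioxane, 100 °C
Reagents that add atoms: carbon monoxide, [C-]#[O+]
Why: Carbonylative Heck reaction; oxidative addition of zerovalent palladium into C–Br, CO insertion to the aroylpalladium, styrene insertion and β-hydride elimination give the E enone. CO pressure suppresses the direct Heck path, and the allylsilane, the trisubstituted alkenes and the hydrogen-bonded 2′-hydroxyl are expected to stay out.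

Step 14
Reactants: 19 the silylated, protected bis-ketone named in step 13
Product: 21 [(1S,2S,6R)-6-(2,4-dihydroxyphenyl)-2-{2,6-dihydroxy-3-[(2E)-3-(4-hydroxyphenyl)prop-2-enoyl]phenyl}-4-methylcyclohex-3-en-1-yl][2,4-dihydroxy-3-(3-methylbut-2-en-1-yl)phenyl]methanone (the target), via desilylated protected ketone 20 (not isolated)
Conditions: HCl (3 M), MeOH/THF, 25 → 40 °C, monitored and stopped at full conversion
Reagents that add atoms: none
Why: Acid-mediated SE2′ protodesilylation; the proton adds to C5 anti to the pseudoaxial C–Si bond, the tertiary β-silyl cation at C4 loses silicon to methanol and the alkene lands at C3=C4 only. The same acid then cleaves the five acetals and transesterifies the acetate, and C1, C2 and C6 are not touched, C1 already being in its thermodynamically preferred all-trans arrangement.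

## Compound list

1 | 3-(trimethylsilyl)prop-2-yn-1-ol | C[Si](C)(C)C#CCO | starting material
2 | (2E)-2-methyl-3-(trimethylsilyl)prop-2-en-1-ol | C[Si](C)(C)/C=C(C)/CO | intermediate
3 | [(1E)-3-bromo-2-methylprop-1-en-1-yl]trimethylsilane | C[Si](C)(C)/C=C(C)/CBr | intermediate
4 | diethyl [(2E)-2-methyl-3-(trimethylsilyl)prop-2-en-1-yl]phosphonate | CCOP(=O)(OCC)C/C(C)=C/[Si](C)(C)C | intermediate
5 | 2,4-dihydroxybenzaldehyde | O=Cc1ccc(O)cc1O | starting material
6 | 2,4-bis(methoxymethoxy)benzaldehyde | COCOc1ccc(C=O)c(OCOC)c1 | intermediate
7 | (1E,3E)-1-trimethylsilyl-2-methyl-4-[2,4-bis(methoxymethoxy)phenyl]buta-1,3-diene | C[Si](C)(C)/C=C(C)/C=C/c1ccc(OCOC)cc1OCOC | intermediate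
8 | 2,4-dihydroxyacetophenone | CC(=O)c1ccc(O)cc1O | starting material
9 | 1-[2-hydroxy-4-(2-methylbut-3-yn-2-yloxy)phenyl]ethanone | CC(=O)c1ccc(OC(C)(C)C#C)cc1O | intermediate
10 | 1-[2-hydroxy-4-(2-methylbut-3-en-2-yloxy)phenyl]ethanone (not isolated) | CC(=O)c1ccc(OC(C)(C)C=C)cc1O | intermediate
11 | 1-[2,4-dihydroxy-3-(3-methylbut-2-en-1-yl)phenyl]ethanone | CC(=O)c1ccc(O)c(CC=C(C)C)c1O | intermediate
12 | 1-[2-hydroxy-4-(methoxymethoxy)-3-(3-methylbut-2-en-1-yl)phenyl]ethanone | CC(=O)c1ccc(OCOC)c(CC=C(C)C)c1O | intermediate
13 | 2,6-dihydroxybenzaldehyde | O=Cc1c(O)cccc1O | starting material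
14 | 2,6-bis(methoxymethoxy)benzaldehyde | COCOc1cccc(OCOC)c1C=O | intermediate
15 | 3-bromo-2,6-bis(methoxymethoxy)benzaldehyde | COCOc1ccc(Br)c(OCOC)c1C=O | intermediate
16 | (2E)-3-[3-bromo-2,6-bis(methoxymethoxy)phenyl]-1-[2-hydroxy-4-(methoxymethoxy)-3-(3-methylbut-2-en-1-yl)phenyl]prop-2-en-1-one | CC(C)=CCc1c(OCOC)ccc(C(=O)/C=C/c2c(OCOC)ccc(Br)c2OCOC)c1O | intermediate
17 | exo cycloadduct, (1S,2S,3R,6R), silicon on C3, alkene C4=C5, aroyl trans to rings B and C, silicon cis to ring B | CC(C)=CCc1c(OCOC)ccc(C(=O)[C@@H]2[C@@H](c3c(OCOC)ccc(Br)c3OCOC)[C@@H]([Si](C)(C)C)C(C)=C[C@H]2c2ccc(OCOC)cc2OCOC)c1O | intermediate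
18 | 4-acetoxystyrene | CC(=O)Oc1ccc(C=C)cc1 | starting material
19 | 17 with Br replaced by (2E)-3-(4-acetoxyphenyl)prop-2-enoyl, (1S,2S,3R,6R) | CC(C)=CCc1c(OCOC)ccc(C(=O)[C@@H]2[C@@H](c3c(OCOC)ccc(C(=O)/C=C/c4ccc(OC(C)=O)cc4)c3OCOC)[C@@H]([Si](C)(C)C)C(C)=C[C@H]2c2ccc(OCOC)cc2OCOC)c1O | intermediate
20 | desilylated 19, alkene C3=C4, (1S,2S,6R) (not isolated) | CC(C)=CCc1c(OCOC)ccc(C(=O)[C@@H]2[C@@H](c3c(OCOC)ccc(C(=O)/C=C/c4ccc(OC(C)=O)cc4)c3OCOC)C=C(C)C[C@H]2c2ccc(OCOC)cc2OCOC)c1O | intermediate
21 | [(1S,2S,6R)-6-(2,4-dihydroxyphenyl)-2-{2,6-dihydroxy-3-[(2E)-3-(4-hydroxyphenyl)prop-2-enoyl]phenyl}-4-methylcyclohex-3-en-1-yl][2,4-dihydroxy-3-(3-methylbut-2-en-1-yl)phenyl]methanone | CC(C)=CCc1c(O)ccc(C(=O)[C@@H]2[C@@H](c3c(O)ccc(C(=O)/C=C/c4ccc(O)cc4)c3O)C=C(C)C[C@H]2c2ccc(O)cc2O)c1O | target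

## Step count and least certain steps

Total step count: 14. Longest linear sequence: 7 steps (steps 1, 2, 3, 5, 12, 13, 14; the branch through steps 6, 7, 8, 11, 12, 13, 14 is equally long).

**Step 12 (key step).**
- Most likely to go wrong: slow cycloaddition, because the silyl-bearing diene terminus must bond to a β-carbon that carries a di-ortho-substituted aryl group; and erosion of exo/endo or facial discrimination. The exo/endo outcome cannot be repaired later, since in the endo adduct rings B and C are trans and epimerisation at C1 does not change that. A stepwise pathway could also lose silicon before ring closure and give an open-chain conjugate adduct.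
- Fallback: 16 and 7 would be combined under electron-transfer catalysis with silver nanoparticles on silica (Ag/SiO2) in CH2Cl2. This is a known, racemic way of cycloadding 2′-hydroxychalcones that does not need a crowded chiral borate. The exo racemate, made of 17 and the mirror-image adduct F1, would be freed from endo isomers on silica and resolved by preparative chromatography on a chiral stationary phase. The route is rejoined at 17.

**Step 13.**
- Most likely to go wrong: slow oxidative addition into the electron-rich, ortho-alkoxy aryl bromide; competition of direct Heck coupling with CO insertion; and acylation of the free 2′-phenol by the aroylpalladium intermediate.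
- Fallback: the ring D enone would be built without CO. Starting from 17, Stille coupling with tributyl(1-ethoxyvinyl)stannane (Pd(PPh3)4, toluene, 100 °C) would give the enol ether F4. Mild aqueous acid (1 M HCl, THF, 0 °C) is expected to hydrolyse the enol ether and remove silicon with allylic shift before the acetals are touched, giving the methyl ketone F5. Claisen–Schmidt condensation of F5 with commercial 4-(methoxymethoxy)benzaldehyde (KOH, EtOH) would give the hexakis(methoxymethyl) chalcone F6. Acidic methanol as in step 14 would return to the route at 21.

**Step 14.**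
- Most likely to go wrong: acid exposure of the free polyphenol. The risks are chroman formation from the prenyl group and the 4′-hydroxyl, addition of an ortho-phenol of ring B or C to the new ring alkene, flavanone closure on ring B, or incomplete acetate cleavage if the reaction is stopped early.
- Fallback: silicon would be removed before any phenol is free, and the phenols would be released without a Brønsted acid. Starting from 17, catalytic TsOH·H2O in CH2Cl2 at 0 °C would give the desilylated bromide F2. The carbonylative Heck reaction of F2 with 18 under the conditions of step 13 would rejoin the route at 20, now isolated. K2CO3 in MeOH would then give the free ring D phenol F3, and ZnBr2 with n-PrSH in CH2Cl2 at 0 °C would cleave the acetals to reach 21.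

**Step 5.**
- Most likely to go wrong: the allylic phosphonate anion is ambident. Reaction through the silyl-bearing carbon followed by Peterson-type loss of silicon, or loss of geometry in the delocalised anion, would lower the yield or the isomeric purity of 7.
- Fallback: the polarity of the olefination would be reversed. Starting from 2, MnO2 in CH2Cl2 would give the silyl enal F7. Starting from 6, NaBH4 in MeOH would give the benzyl alcohol F8. MsCl, Et3N and LiCl would give the benzyl chloride F9, used at once, and NaP(O)(OEt)2 in THF (Michaelis–Becker reaction) would give the benzyl phosphonate F10. Olefination of F7 with the anion of F10 (NaH, THF) is not ambident and would return to the route at 7.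

**Step 7.**
- Most likely to go wrong: over-reduction to the saturated ether; chromene formation on heating if alkyne is left; or partial migration to C5.
- Fallback: direct C-prenylation of the phenoxide of 8 with prenyl bromide in aqueous KOH, a known but low-yielding electrophilic alkylation, with chromatographic removal of the isomers. It sets out from 8 and returns at 11 and makes no new compound.

## Further compounds

F1 | step 12 | mirror image of 17, (1R,2R,3S,6S) | CC(C)=CCc1c(OCOC)ccc(C(=O)[C@H]2[C@H](c3c(OCOC)ccc(Br)c3OCOC)[C@H]([Si](C)(C)C)C(C)=C[C@@H]2c2ccc(OCOC)cc2OCOC)c1O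
F4 | step 13 | 17 with Br replaced by 1-ethoxyethenyl | CC(C)=CCc1c(OCOC)ccc(C(=O)[C@@H]2[C@@H](c3c(OCOC)ccc(C(=C)OCC)c3OCOC)[C@@H]([Si](C)(C)C)C(C)=C[C@H]2c2ccc(OCOC)cc2OCOC)c1O
F5 | step 13 | desilylated ring B methyl ketone, alkene C3=C4, (1S,2S,6R) | CC(C)=CCc1c(OCOC)ccc(C(=O)[C@@H]2[C@@H](c3c(OCOC)ccc(C(C)=O)c3OCOC)C=C(C)C[C@H]2c2ccc(OCOC)cc2OCOC)c1O
F6 | step 13 | hexakis(methoxymethyl) ether of 21 with free 2′-hydroxyl on ring A | CC(C)=CCc1c(OCOC)ccc(C(=O)[C@@H]2[C@@H](c3c(OCOC)ccc(C(=O)/C=C/c4ccc(OCOC)cc4)c3OCOC)C=C(C)C[C@H]2c2ccc(OCOC)cc2OCOC)c1O
F2 | step 14 | desilylated 17, alkene C3=C4, (1S,2S,6R) | CC(C)=CCc1c(OCOC)ccc(C(=O)[C@@H]2[C@@H](c3c(OCOC)ccc(Br)c3OCOC)C=C(C)C[C@H]2c2ccc(OCOC)cc2OCOC)c1O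
F3 | step 14 | 20 with free ring D phenol | CC(C)=CCc1c(OCOC)ccc(C(=O)[C@@H]2[C@@H](c3c(OCOC)ccc(C(=O)/C=C/c4ccc(O)cc4)c3OCOC)C=C(C)C[C@H]2c2ccc(OCOC)cc2OCOC)c1O
F7 | step 5 | (2E)-2-methyl-3-(trimethylsilyl)prop-2-enal | C[Si](C)(C)/C=C(C)/C=O
F8 | step 5 | [2,4-bis(methoxymethoxy)phenyl]methanol | COCOc1ccc(CO)c(OCOC)c1
F9 | step 5 | 1-(chloromethyl)-2,4-bis(methoxymethoxy)benzene | COCOc1ccc(CCl)c(OCOC)c1
F10 | step 5 | diethyl {[2,4-bis(methoxymethoxy)phenyl]methyl}phosphonate | CCOP(=O)(OCC)Cc1ccc(OCOC)cc1OCOC
F0 | step 7 | none | none
A1 | alternative 1 | 3-[2,4-bis(methoxymethoxy)phenyl]cyclobutan-1-one | O=C1CC(c2ccc(OCOC)cc2OCOC)C1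
A2 | alternative 1 | propyne | CC#C
A3 | alternative 1 | (5R)-5-[2,4-bis(methoxymethoxy)phenyl]-3-methylcyclohex-2-en-1-one | O=C1C=C(C)C[C@@H](c2ccc(OCOC)cc2OCOC)C1
A4 | alternative 2 | acyclic triene ester with vinyl on C2 and 2-methylallyl on C6 | COC(=O)[C@H]([C@@H](c1c(OCOC)ccc(Br)c1OCOC)C=C)[C@@H](CC(C)=C)c1ccc(OCOC)cc1OCOC
A5 | alternative 2 | all-trans methyl 2,6-diaryl-4-methylcyclohex-3-ene-1-carboxylate | COC(=O)[C@@H]1[C@@H](c2c(OCOC)ccc(Br)c2OCOC)C=C(C)C[C@H]1c1ccc(OCOC)cc1OCOC
A6 | alternative 3 | (Z)-keto acetate with silyl ether on the ring C 4-oxygen (C6 configuration not defined) | CC(C)=CCc1c(OCOC)ccc(C(=O)C[C@@H](c2c(OCOC)ccc(Br)c2OCOC)/C=C(C)\CC(OC(C)=O)c2ccc(O[Si](C)(C)C(C)(C)C)cc2OCOC)c1OCOC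
A7 | alternative 3 | all-trans cyclohexene with free 4-hydroxyl on ring C | CC(C)=CCc1c(OCOC)ccc(C(=O)[C@@H]2[C@@H](c3c(OCOC)ccc(Br)c3OCOC)C=C(C)C[C@H]2c2ccc(O)cc2OCOC)c1OCOC
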